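**Retrosynthetic overview**
1. Glyceride ester: open (S)-glycidyl acetate (from (R)-glycidol) with the C20 diketo acid at the epoxide CH2.
2. Side chain: asymmetric hydrogenation of an (E)-3-methyl-2-enoic acid sets the chain methyl centre. The enoic acid comes from alkylating a ring methyl ketone with a C5 bromo acid, and the 3-oxobutyl ketone is carried as a butenyl group (Wacker).
3. Ring methyl ketone (both ring stereocentres and the quaternary carbon): one enantioselective proton-initiated cation–olefin cyclisation of an acyclic tertiary silyl ether, ended by a 1,2-methyl shift (semipinacol).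
4. Acyclic precursor: anti-carbomagnesiation of the propargylic alcohol from hex-1-en-5-yne and acetone with the Grignard reagent of 5-bromo-2-methylpent-2-ene.
5. Ring order: the cyclohexane is the only ring and is formed in step 4.

Assumption: the facial sense of the two chiral reagents (the (R)-binaphthol·SnCl4 acid in step 4, the (S)-BINAP ruthenium catalyst in step 7) is taken to give the configurations drawn; if either proves opposite, its mirror-image ligand is used.

**Step 1**
Reactants: 1 hex-1-en-5-yne; 2 acetone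
Product: 4 2-methyloct-7-en-3-yn-2-ol, via lithium hex-5-en-1-ynide 3 (not isolated)
Conditions: n-BuLi (1.05 equiv), THF, −78 °C, 30 min; then 2 (1.2 equiv), −78 → 0 °C; H2O work-up
Reagents that add atoms: none
Why: Deprotonation of the terminal alkyne and 1,2-addition of the lithium acetylide to the ketone (alkynylation); no stereocentre is formed.

**Step 2**
Reactants: 4 2-methyloct-7-en-3-yn-2-ol; 5 5-bromo-2-methylpent-2-ene
Product: 8 (3E)-2-methyl-3-(4-methylpent-3-en-1-yl)octa-3,7-dien-2-ol, via (4-methylpent-3-en-1-yl)magnesium bromide 6 (not isolated), via cyclic alkenylmagnesium alkoxide 7 (not isolated)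
Conditions: 5, Mg, THF, 25 → 40 °C (gives 6); 4, MeMgBr (1.0 equiv), THF, 0 °C; then 6 (2.0 equiv), CuBr·SMe2 (10 mol %), THF/toluene, 60 °C, 12 h; H2O work-up
Reagents that add atoms: none
Why: Alkoxide-directed, copper-catalysed anti-carbomagnesiation of a propargylic alcohol puts the new alkyl group on the carbon next to the carbinol and magnesium on the far carbon in a five-membered chelate, so protonation gives the 3E alkene with the two chains cis, the geometry the cyclisation needs.

**Step 3**
Reactants: 8 (3E)-2-methyl-3-(4-methylpent-3-en-1-yl)octa-3,7-dien-2-ol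
Product: 9 triethyl{[(3E)-2-methyl-3-(4-methylpent-3-en-1-yl)octa-3,7-dien-2-yl]oxy}silane
Conditions: Et3SiOTf (1.3 equiv), 2,6-lutidine (2.0 equiv), CH2Cl2, −78 → 0 °C
Reagents that add atoms: triethylsilyl trifluoromethanesulfonate, CC[Si](CC)(CC)OS(=O)(=O)C(F)(F)F
Why: Silyl triflate silylation of a tertiary alcohol; the silyl ether resists ionisation under the Lewis-acidic conditions of step 4 and supplies the oxygen lone pair that drives the shift.

**Step 4**
Reactants: 9 triethyl{[(3E)-2-methyl-3-(4-methylpent-3-en-1-yl)octa-3,7-dien-2-yl]oxy}silane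
Product: 11 1-[(1R,2R)-2-(but-3-en-1-yl)-1,3,3-trimethylcyclohexyl]ethan-1-one, via O-triethylsilyl oxocarbenium ion 10 (not isolated)
Conditions: (R)-2′-(2-fluorobenzyloxy)-1,1′-binaphthalen-2-ol·SnCl4 (1.2 equiv, premixed), toluene, −78 °C, 48 h; aq. NaHCO3 (the binaphthol is recovered)
Reagents that add atoms: none
Why: Proposed new method: the SnCl4-activated chiral binaphthol proton is delivered to the electron-rich isopropylidene of the chair-folded substrate, the CH carbon of the (E)-allylic silyl ether alkene closes the six-membered ring on the incipient tertiary cation, and the cation developing next to the silyloxy carbon is quenched at once by a 1,2-methyl shift anti to the new C–C bond (semipinacol, giving 10, which loses Et3Si+), so anti addition across the alkene of defined geometry sets the ring CH and the acetyl-bearing quaternary carbon as the (1R,2R) pair while the chiral acid selects the enantiomeric fold; the closest known chemistry is the Yamamoto–Ishihara enantioselective proton-initiated polyene cyclisation of silyl ethers with this type of acid and Overman's pinacol-terminated Prins cyclisations, but a proton-initiated, methyl-shift-terminated, enantioselective version has not been shown.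

**Step 5**
Reactants: 11 1-[(1R,2R)-2-(but-3-en-1-yl)-1,3,3-trimethylcyclohexyl]ethan-1-one; 12 (2E)-4-bromo-3-methylbut-2-enoic acid
Product: 15 (2E)-6-[(1R,2R)-2-(but-3-en-1-yl)-1,3,3-trimethylcyclohexyl]-3-methyl-6-oxohex-2-enoic acid, via lithium enolate 13 (not isolated), via lithium carboxylate 14 (not isolated)
Conditions: 11, LiN(i-Pr)2 (1.1 equiv), THF, −78 °C (gives 13); 12, LiN(SiMe3)2 (1.0 equiv), THF, −78 °C (gives 14); combine, DMPU (4 equiv), −78 → 0 °C, 4 h; 1 M HCl
Reagents that add atoms: none
Why: Enolate alkylation (SN2 at the primary allylic bromide): the acetyl methyl is the only enolisable position because the other α-carbon is quaternary, the carboxyl group is masked as its unreactive lithium salt, and the E alkene geometry is carried over unchanged.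

**Step 6**
Reactants: 15 (2E)-6-[(1R,2R)-2-(but-3-en-1-yl)-1,3,3-trimethylcyclohexyl]-3-methyl-6-oxohex-2-enoic acid
Product: 16 (2E)-3-methyl-6-oxo-6-[(1R,2R)-1,3,3-trimethyl-2-(3-oxobutyl)cyclohexyl]hex-2-enoic acid
Conditions: PdCl2 (10 mol %), CuCl (20 mol %), O2 (1 atm), DMF/H2O (7:1), 25 °C, 24 h
Reagents that add atoms: water, O
Why: Tsuji–Wacker oxidation converts only the terminal monosubstituted alkene into the methyl ketone (Markovnikov); the conjugated trisubstituted alkene is inert and no stereocentre is touched.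

**Step 7**
Reactants: 16 (2E)-3-methyl-6-oxo-6-[(1R,2R)-1,3,3-trimethyl-2-(3-oxobutyl)cyclohexyl]hex-2-enoic acid
Product: 17 (3R)-3-methyl-6-oxo-6-[(1R,2R)-1,3,3-trimethyl-2-(3-oxobutyl)cyclohexyl]hexanoic acid
Conditions: Ru(OAc)2[(S)-BINAP] (1 mol %), H2 (100 atm), MeOH, 25 °C, 24 h
Reagents that add atoms: none
Why: Carboxylate-directed Noyori asymmetric hydrogenation of an (E)-3-methyl-2-enoic acid (as in geranic acid to citronellic acid) sets the 3R methyl centre by catalyst control and leaves the two unfunctionalised ketones alone.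

**Step 8**
Reactants: 18 (R)-glycidol
Product: 19 (S)-glycidyl acetate
Conditions: Ac2O (1.2 equiv), Et3N (1.5 equiv), DMAP (5 mol %), CH2Cl2, 0 °C, 1 h
Reagents that add atoms: acetic anhydride, CC(=O)OC(C)=O
Why: DMAP-catalysed O-acetylation of the primary alcohol; the stereocentre is not touched (the descriptor changes from R to S only through the priority rules).

**Step 9**
Reactants: 17 (3R)-3-methyl-6-oxo-6-[(1R,2R)-1,3,3-trimethyl-2-(3-oxobutyl)cyclohexyl]hexanoic acid; 19 (S)-glycidyl acetate
Product: 20 [(2R)-3-(acetyloxy)-2-hydroxypropyl] (3R)-3-methyl-6-oxo-6-[(1R,2R)-1,3,3-trimethyl-2-(3-oxobutyl)cyclohexyl]hexanoate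
Conditions: Co(salen)(OAc) (2 mol %; salen = N,N′-bis(3,5-di-tert-butylsalicylidene)cyclohexane-1,2-diamine dianion, racemic), i-Pr2NEt (0.2 equiv), t-BuOMe, 25 °C, 24 h
Reagents that add atoms: none
Why: Cobalt-salen-catalysed ring opening of a terminal epoxide by a carboxylic acid occurs at the CH2 carbon, so the epoxide stereocentre is kept and becomes the 2R secondary alcohol flanked by the two esters; mild, nearly neutral conditions suppress acyl migration.

**Compound list**
1 | hex-1-en-5-yne | C=CCCC#C | starting material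
2 | acetone | CC(C)=O | starting material
3 | lithium hex-5-en-1-ynide | [Li]C#CCCC=C | intermediate
4 | 2-methyloct-7-en-3-yn-2-ol | CC(C)(O)C#CCCC=C | intermediate
5 | 5-bromo-2-methylpent-2-ene | CC(C)=CCCBr | starting material
6 | (4-methylpent-3-en-1-yl)magnesium bromide | CC(C)=CCC[Mg]Br | intermediate
7 | cyclic alkenylmagnesium alkoxide, 3-(but-3-en-1-yl)-5,5-dimethyl-4-(4-methylpent-3-en-1-yl)-2,5-dihydro-1,2-oxamagnesole | CC(C)=CCCC1=C(CCC=C)[Mg]OC1(C)C | intermediate
8 | (3E)-2-methyl-3-(4-methylpent-3-en-1-yl)octa-3,7-dien-2-ol | CC(C)=CCC/C(=C\CCC=C)C(C)(C)O | intermediate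
9 | triethyl{[(3E)-2-methyl-3-(4-methylpent-3-en-1-yl)octa-3,7-dien-2-yl]oxy}silane | CC(C)=CCC/C(=C\CCC=C)C(C)(C)O[Si](CC)(CC)CC | intermediate
10 | O-triethylsilyl oxocarbenium ion of ketone 11 | C=CCC[C@@H]1C(C)(C)CCC[C@@]1(C)C(C)=[O+][Si](CC)(CC)CC | intermediate
11 | 1-[(1R,2R)-2-(but-3-en-1-yl)-1,3,3-trimethylcyclohexyl]ethan-1-one | C=CCC[C@@H]1C(C)(C)CCC[C@@]1(C)C(C)=O | intermediate
12 | (2E)-4-bromo-3-methylbut-2-enoic acid | BrC/C(C)=C/C(=O)O | starting material
13 | lithium enolate of 11, lithium 1-[(1R,2R)-2-(but-3-en-1-yl)-1,3,3-trimethylcyclohexyl]ethen-1-olate | C=CCC[C@@H]1C(C)(C)CCC[C@@]1(C)C(=C)O[Li] | intermediate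
14 | lithium (2E)-4-bromo-3-methylbut-2-enoate | BrC/C(C)=C/C(=O)O[Li] | intermediate
15 | (2E)-6-[(1R,2R)-2-(but-3-en-1-yl)-1,3,3-trimethylcyclohexyl]-3-methyl-6-oxohex-2-enoic acid | C=CCC[C@@H]1C(C)(C)CCC[C@@]1(C)C(=O)CC/C(C)=C/C(=O)O | intermediate
16 | (2E)-3-methyl-6-oxo-6-[(1R,2R)-1,3,3-trimethyl-2-(3-oxobutyl)cyclohexyl]hex-2-enoic acid | CC(=O)CC[C@@H]1C(C)(C)CCC[C@@]1(C)C(=O)CC/C(C)=C/C(=O)O | intermediate
17 | (3R)-3-methyl-6-oxo-6-[(1R,2R)-1,3,3-trimethyl-2-(3-oxobutyl)cyclohexyl]hexanoic acid | CC(=O)CC[C@@H]1C(C)(C)CCC[C@@]1(C)C(=O)CC[C@@H](C)CC(=O)O | intermediate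
18 | (R)-glycidol, [(2R)-oxiran-2-yl]methanol | OC[C@@H]1CO1 | starting material
19 | (S)-glycidyl acetate, [(2S)-oxiran-2-yl]methyl acetate | CC(=O)OC[C@@H]1CO1 | intermediate
20 | [(2R)-3-(acetyloxy)-2-hydroxypropyl] (3R)-3-methyl-6-oxo-6-[(1R,2R)-1,3,3-trimethyl-2-(3-oxobutyl)cyclohexyl]hexanoate (CNP0140002.1) | CC(=O)CC[C@@H]1C(C)(C)CCC[C@@]1(C)C(=O)CC[C@@H](C)CC(=O)OC[C@H](O)COC(C)=O | target

**Step count and risks**
Total steps: 9. Longest linear sequence: 8 (steps 1–7, then 9); step 8 is a one-step side branch.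

The three steps most likely to fail:

Step 4 (the proposed new cascade). Risks are ionisation of the tertiary allylic silyl ether, direct protonation of the inner alkene (methyl shift without ring closure) and low enantioselectivity.

Step 2 (carbomagnesiation of a tertiary, internal propargylic alcohol with a primary alkyl Grignard reagent; risks are low conversion and reduction by β-hydride transfer). The fallback replaces alkyne carbometalation by carbonyl condensation, sets out from 5 and comes back at 8. The lithium enolate of methyl acetate (LiN(i-Pr)2, THF/DMPU) is alkylated with 5 to give methyl 6-methylhept-5-enoate F1. Aldol addition of its enolate to pent-4-enal and mesylate elimination (MsCl, Et3N, then DBU) give methyl (2E)-2-(4-methylpent-3-en-1-yl)hepta-2,6-dienoate F2, the thermodynamic E isomer, purified by chromatography. Double addition of MeLi (2.5 equiv, THF, −78 → 0 °C) to the ester gives 8.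

Step 5 (alkylation of a hindered ketone enolate with a carboxylate-bearing allylic bromide; risks are poor solubility, proton transfer and double alkylation). The fallback changes both partners, sets out from 11 (and 12) and comes back at 15. Ketone 11 is condensed with N,N-dimethylhydrazine (TsOH cat., EtOH, reflux) to give 1-[(1R,2R)-2-(but-3-en-1-yl)-1,3,3-trimethylcyclohexyl]ethan-1-one N,N-dimethylhydrazone F3. Acid 12 is esterified (Me3SiCHN2, MeOH/toluene) to methyl (2E)-4-bromo-3-methylbut-2-enoate F4. The aza-enolate of F3 (LiN(i-Pr)2, THF, −78 °C) is alkylated with F4 to give methyl (2E)-6-[(1R,2R)-2-(but-3-en-1-yl)-1,3,3-trimethylcyclohexyl]-6-(2,2-dimethylhydrazinylidene)-3-methylhex-2-enoate F5. One-pot saponification (LiOH, THF/H2O) and hydrazone hydrolysis (aq. oxalic acid) give 15.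

**Further compounds**
F1 | step 2 | methyl 6-methylhept-5-enoate | CC(C)=CCCCC(=O)OC
F2 | step 2 | methyl (2E)-2-(4-methylpent-3-en-1-yl)hepta-2,6-dienoate | CC(C)=CCC/C(=C\CCC=C)C(=O)OC
F3 | step 5 | 1-[(1R,2R)-2-(but-3-en-1-yl)-1,3,3-trimethylcyclohexyl]ethan-1-one N,N-dimethylhydrazone | C=CCC[C@@H]1C(C)(C)CCC[C@@]1(C)C(C)=NN(C)C
F4 | step 5 | methyl (2E)-4-bromo-3-methylbut-2-enoate | BrC/C(C)=C/C(=O)OC
F5 | step 5 | methyl (2E)-6-[(1R,2R)-2-(but-3-en-1-yl)-1,3,3-trimethylcyclohexyl]-6-(2,2-dimethylhydrazinylidene)-3-methylhex-2-enoate | C=CCC[C@@H]1C(C)(C)CCC[C@@]1(C)C(CC/C(C)=C/C(=O)OC)=NN(C)C
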